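## Analysis of the target

Target 22 is methyl 7-hydroxy-5-[2-(4-hydroxyphenyl)ethyl]-2,2-dimethyl-8-(3-methylbut-2-en-1-yl)-2H-chromene-6-carboxylate. Its core, ring A, is a benzene ring with all six carbons substituted. Numbered as a benzoate, C1 carries CO2Me, C2 a free hydroxyl (O2), C3 a prenyl group, C4 the pyran oxygen (O4), C5 the pyran vinyl carbon C4', and C6 a two-carbon chain (Cα on C6) ending in the 4-hydroxyphenyl ring C. Ring B is the 2,2-dimethyl-2H-pyran fused along C4–C5. There is no stereocentre and neither alkene has a geometry to set, so the problem is one of regiochemistry only. The sensitive groups are the chromene (acid, oxidants), the prenyl group next to the free O2 hydroxyl (acid closes it to a chroman), the electron-rich phenols and the chelated salicylate ester. The difficulty is that the C6 chain is meta to both ring oxygens, so neither electrophilic substitution nor ortho-metalation can place it; the C1 ester is flanked on both sides; and C3 and C5, both ortho to O4, must receive different five-carbon units. The strategy rests on C6 and C1: two adjacent carbon substituents, with C1 next to O2. This is the pattern left when a carbon nucleophile and then a carbon electrophile add across the C1–C6 bond of an aryne flanked by an alkoxy group, and that aryne comes from a symmetrical 5-fluororesorcinol diether.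

## Retrosynthetic reasoning

Ring B is removed first, by cutting O4–C2' and C5–C4' of 22. This leads to triol 19 and 3-methylbut-2-enal 20, joined in the forward sense through ortho-quinone methide 21. The chromene is the most fragile part of 22, so it is made last. At that stage C5 is the only unsubstituted carbon of ring A, so the annulation has one site to choose on that ring.

Triol 19 is traced to the bis-silyl ether 18. O4 and the ring C phenol must be blocked while O2 is functionalized, and silyl ethers are chosen because they are removed with fluoride. Acid would close the C3 prenyl group onto a neighbouring phenol.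

The C3–prenyl bond of 18 is cut next, by a [3,3] shift back to the tertiary allyl ether 16 (forward through dienone 17). Direct C-prenylation of a resorcylate would be spread over C3, C5 and oxygen. From O2 the only ortho carbon bearing hydrogen is C3, because C1 carries the ester. Ether 16 is cut at its O2–C bond to phenol 12 and carbonate 15, and 15 comes from alcohol 13 through alkoxide 14.

Phenol 12 goes back to diol 11 and then to the bis-acetal 10. The two acetals are removed together before any prenyl unit is present, so the only acidic step of the route meets no acid-sensitive group. The two hydroxyls of 11 are then told apart by the hydrogen bond of O2 to the ester carbonyl, which leaves O4 as the one that is silylated.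

The key disconnection cuts C6–Cα and C1–CO2Me of 10 in one operation. It gives the fluoroarene 2, the Grignard reagent 5 and methyl chloroformate 6, by way of aryllithium 7, aryne 8 and arylmagnesium 9. The cut is made here because these are the two bonds that no phenol-directed reaction can form: one meta to both oxygens, the other at a doubly flanked carbon. What is gained is that a symmetrical, trisubstituted arene becomes the correctly pentasubstituted ring A core in one flask. The forward reaction must metalate 2 next to fluorine, add 5 to the aryne carbon remote from the flanking oxygen, and acylate the resulting anion.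

Fluoroarene 2 is the bis-acetal of the purchased diol 1. Reagent 5 comes from bromide 4, the silyl ether of the purchased bromophenol 3. The silyl group on ring C is triisopropylsilyl so that it outlasts the acidic acetal cleavage and can later be distinguished from the O4 silyl ether if needed.

## Alternatives that were turned down

Alternative 1: Ring A is cut at C1–C6 and C2–C3, which opens it to the acyclic enone A2 and dimethyl malonate A3. In the forward step the anion of A3 adds to the β-carbon of A2 and the α'-enolate closes onto a malonate ester, giving the cyclohexanedione ester A1. Oxidation must then turn A1 into the resorcylate, and desilylation would meet the route at 19.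
- For: the materials are cheap, the prenyl group sits on C3 from the start with no regiochemical question, and no protecting-group work on O2 and O4 is needed. On step count and on the placement of the C3 substituent it is stronger than the chosen route.
- Against: A1 is four hydrogens short of aromatic. Dehydrogenating such a β-diketo ester needs halogen or quinone oxidants, which also attack the trisubstituted prenyl alkene or drive oxidative closure onto an enol oxygen. Halogen-mediated aromatization in an alcohol tends to etherify O4, which must stay free for ring B. The β-keto ester can also decarboxylate.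
- Comparison: the chosen route keeps ring A aromatic from the first step, so no oxidation is ever run in the presence of the prenyl group, and its main risk lies early, on inexpensive material.

Alternative 2: Ring A is cut at C5–C6 and C1–C2 into the oxygenated diene A5 and the ynoate A6. A thermal [4+2] addition followed by loss of the methoxy and silyl groups on acidic work-up gives the resorcylate A4. A4 is only a desilylation and the annulation of step 11 away from 22.
- For: it is the most convergent plan, putting all six ring A substituents or their precursors in place in one step. The regiochemistry follows from pairing the nucleophilic CH2 terminus of A5 with the β-carbon of A6. On convergence and step economy it is clearly stronger.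
- Against: A6 carries a β-alkyl group and only one activating ester, so it is a weak dienophile that needs prolonged heating. A5 is hindered by its central prenyl group and its doubly substituted terminus, is hydrolytically fragile, and is prone to silyl transfer at such temperatures. The whole route would rest on this one demanding cycloaddition.
- Comparison: the chosen route is longer, but its key step joins robust partners by a reaction with close precedent on exactly this oxygenation pattern.

Alternative 3: Ring B is cut at C4'–C3' and O4–C2', giving the salicylaldehyde A8 and 2-methylprop-1-enylmagnesium bromide A9. A9 adds to the formyl group, the benzylic alkoxide dehydrates to an ortho-quinone methide, and oxa-6π closure gives chromene A7. Desilylation of A7 would give 22.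
- For: the site of ring B is fixed by where the formyl group sits, not by the nucleophilicity of a crowded C5, and the ring C phenol stays protected during ring closure. On those two points it is stronger than step 11.
- Against: it builds only ring B, so the hexasubstituted ring A problem is untouched. A8 requires formylation at C5 of an arene that already carries the acid-sensitive prenyl group. A9 must be used in excess to consume two phenols while the methyl ester is exposed. Two steps replace one annulation.
- Comparison: the chosen route reaches the same kind of quinone methide directly from 19 and 20, and its key step solves ring A, which this alternative leaves open.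

Key step: step 4

## Route

Step 1
Reactants: 1 5-fluorobenzene-1,3-diol
Product: 2 1-fluoro-3,5-bis(methoxymethoxy)benzene
Conditions: MOMCl (2.5 equiv), i-Pr2NEt, CH2Cl2, 0 °C → rt
Reagents that add atoms: chloromethyl methyl ether (MOMCl), COCCl
Why: O-alkylation of both phenols by the reactive α-chloro ether under amine base; the acetals are base-stable, coordinate lithium and come off later under mild acid.

Step 2
Reactants: 3 4-(2-bromoethyl)phenol
Product: 4 [4-(2-bromoethyl)phenoxy]triisopropylsilane
Conditions: TIPSCl, imidazole, CH2Cl2, 0 °C → rt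
Reagents that add atoms: chlorotriisopropylsilane (TIPSCl), CC(C)[Si](Cl)(C(C)C)C(C)C
Why: Imidazole-promoted silylation of the phenol; the weak base avoids phenoxide attack on the primary bromide, and the bulky silyl ether tolerates magnesium insertion and later acidic methanol.

Step 3
Reactants: 4 [4-(2-bromoethyl)phenoxy]triisopropylsilane
Product: 5 {2-[4-(triisopropylsilyloxy)phenyl]ethyl}magnesium bromide (THF solution, titrated and used directly)
Conditions: Mg turnings, I2 (cat.), THF, slow addition, rt → 40 °C
Reagents that add atoms: magnesium, [Mg]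
Why: Grignard formation by insertion of magnesium into the primary C–Br bond; the aryl silyl ether is inert, and slow addition at high dilution limits Wurtz homocoupling.

Step 4
Reactants: 2 1-fluoro-3,5-bis(methoxymethoxy)benzene; 5 {2-[4-(triisopropylsilyloxy)phenyl]ethyl}magnesium bromide; 6 methyl chloroformate
Product: 10 methyl 2,4-bis(methoxymethoxy)-6-{2-[4-(triisopropylsilyloxy)phenyl]ethyl}benzoate, via [2-fluoro-4,6-bis(methoxymethoxy)phenyl]lithium 7 (not isolated), via 3,5-bis(methoxymethoxy)benzyne 8 (not isolated), via the arylmagnesium bromide 9 (not isolated)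
Conditions: s-BuLi (1.05 equiv), THF, −78 °C; 5 (2 equiv), −78 °C → rt; 6 (5 equiv), −78 °C → rt
Reagents that add atoms: none
Why: s-BuLi removes the proton of 2 between fluorine and an acetal oxygen (the two such sites are equivalent), giving 7, which is stable at −78 °C and loses LiF on warming to form aryne 8 in the presence of 5. The C–O bond next to the strained bond distorts and polarizes 8 so that the carbon remote from the acetal is the more electrophilic; 5 adds there, leaving the carbon–magnesium bond of 9 beside the acetal oxygen, where it is stabilized inductively and by chelation. Acylation of 9 by 6 then forms the C1 ester. The closest known reaction type is the carbomagnesiation of a 3-alkoxyaryne generated from an ortho-lithiated fluoroarene, followed by electrophilic quench. No ring is closed and no stereocentre is formed; the step makes the C6–Cα and C1–carboxyl bonds. It needs three selectivities: the site of metalation, secured by the acidifying fluorine together with one coordinating acetal at low temperature; the orientation of addition to 8, secured by the flanking oxygen; and acylation of 9 without attack on the product, secured by the doubly flanked ester and by an excess of 6 added cold, which also destroys surplus 5.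

Step 5
Reactants: 10 methyl 2,4-bis(methoxymethoxy)-6-{2-[4-(triisopropylsilyloxy)phenyl]ethyl}benzoate
Product: 11 methyl 2,4-dihydroxy-6-{2-[4-(triisopropylsilyloxy)phenyl]ethyl}benzoate
Conditions: HCl (ca. 1 M), MeOH, rt → 40 °C
Reagents that add atoms: none
Why: Acid-catalysed acetal exchange to methanol frees both phenols, the O2 acetal first (assisted by the ester carbonyl); the aryl triisopropylsilyl ether is far less acid-labile, and the methyl ester cannot change in methanol.

Step 6
Reactants: 11 methyl 2,4-dihydroxy-6-{2-[4-(triisopropylsilyloxy)phenyl]ethyl}benzoate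
Product: 12 methyl 4-(tert-butyldimethylsilyloxy)-2-hydroxy-6-{2-[4-(triisopropylsilyloxy)phenyl]ethyl}benzoate
Conditions: TBSCl (1.05 equiv), imidazole, CH2Cl2, 0 °C
Reagents that add atoms: tert-butylchlorodimethylsilane (TBSCl), CC(C)(C)[Si](C)(C)Cl
Why: Selective silylation of the unhindered, more acidic O4 hydroxyl; the O2 hydroxyl is held in a hydrogen bond to the ester carbonyl and is shielded by the ester.

Step 7
Reactants: 13 2-methylbut-3-en-2-ol
Product: 15 tert-butyl 2-methylbut-3-en-2-yl carbonate, via lithium 2-methylbut-3-en-2-olate 14 (not isolated)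
Conditions: n-BuLi, THF, −78 °C; Boc2O, −78 °C → rt; H2O
Reagents that add atoms: di-tert-butyl dicarbonate (Boc2O), CC(C)(C)OC(=O)OC(=O)OC(C)(C)C
Why: Acylation of the tertiary lithium alkoxide by the dicarbonate; deprotonation first overcomes the low nucleophilicity of the tertiary alcohol.

Step 8
Reactants: 12 methyl 4-(tert-butyldimethylsilyloxy)-2-hydroxy-6-{2-[4-(triisopropylsilyloxy)phenyl]ethyl}benzoate; 15 tert-butyl 2-methylbut-3-en-2-yl carbonate
Product: 16 methyl 4-(tert-butyldimethylsilyloxy)-2-[(2-methylbut-3-en-2-yl)oxy]-6-{2-[4-(triisopropylsilyloxy)phenyl]ethyl}benzoate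
Conditions: Pd(PPh3)4 (5 mol %), 15 (2 equiv), THF, 4 Å MS, 0 °C → rt
Reagents that add atoms: none
Why: Tsuji–Trost O-allylation: zerovalent palladium ionizes the carbonate with loss of CO2, the released tert-butoxide deprotonates the phenol, and the phenoxide attacks the more substituted allyl terminus under kinetic control at low temperature; O2 is the only free hydroxyl.

Step 9
Reactants: 16 methyl 4-(tert-butyldimethylsilyloxy)-2-[(2-methylbut-3-en-2-yl)oxy]-6-{2-[4-(triisopropylsilyloxy)phenyl]ethyl}benzoate
Product: 18 methyl 4-(tert-butyldimethylsilyloxy)-2-hydroxy-3-(3-methylbut-2-en-1-yl)-6-{2-[4-(triisopropylsilyloxy)phenyl]ethyl}benzoate, via the C3-allylated cyclohexadienone 17 (not isolated)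
Conditions: PhMe, 110–120 °C, sealed tube
Reagents that add atoms: none
Why: Aromatic Claisen rearrangement: the [3,3] shift can only end at C3, because the other ortho carbon of O2 (C1) bears the ester; allyl inversion turns the tertiary ether into the 3-methylbut-2-enyl group, and tautomerization of 17 restores the chelated phenol under neutral conditions.

Step 10
Reactants: 18 methyl 4-(tert-butyldimethylsilyloxy)-2-hydroxy-3-(3-methylbut-2-en-1-yl)-6-{2-[4-(triisopropylsilyloxy)phenyl]ethyl}benzoate
Product: 19 methyl 2,4-dihydroxy-6-[2-(4-hydroxyphenyl)ethyl]-3-(3-methylbut-2-en-1-yl)benzoate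
Conditions: TBAF (2.5 equiv), AcOH, THF, 0 °C → rt
Reagents that add atoms: none
Why: Fluoride cleaves both aryl silyl ethers; the acetic acid buffer keeps the phenols protonated and is too weak to close the prenyl group onto O2 or O4.

Step 11
Reactants: 19 methyl 2,4-dihydroxy-6-[2-(4-hydroxyphenyl)ethyl]-3-(3-methylbut-2-en-1-yl)benzoate; 20 3-methylbut-2-enal
Product: 22 methyl 7-hydroxy-5-[2-(4-hydroxyphenyl)ethyl]-2,2-dimethyl-8-(3-methylbut-2-en-1-yl)-2H-chromene-6-carboxylate, via the ortho-quinone methide 21 (not isolated)
Conditions: 20 (2 equiv), ethylenediammonium diacetate (20 mol %), PhMe, 110 °C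
Reagents that add atoms: none
Why: Phenol–enal annulation: the ammonium salt activates 20 as an iminium ion, C5 (ortho to O4, para to O2, the only free carbon of ring A) attacks it, elimination gives 21, and oxa-6π electrocyclization closes ring B; the monophenol of ring C is far less nucleophilic than the resorcinol ring A.

## Compound list

1 | 5-fluorobenzene-1,3-diol | Oc1cc(O)cc(F)c1 | starting material
2 | 1-fluoro-3,5-bis(methoxymethoxy)benzene | COCOc1cc(F)cc(OCOC)c1 | intermediate
3 | 4-(2-bromoethyl)phenol | Oc1ccc(CCBr)cc1 | starting material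
4 | [4-(2-bromoethyl)phenoxy]triisopropylsilane | BrCCc1ccc(O[Si](C(C)C)(C(C)C)C(C)C)cc1 | intermediate
5 | {2-[4-(triisopropylsilyloxy)phenyl]ethyl}magnesium bromide | Br[Mg]CCc1ccc(O[Si](C(C)C)(C(C)C)C(C)C)cc1 | intermediate
6 | methyl chloroformate | COC(=O)Cl | starting material
7 | [2-fluoro-4,6-bis(methoxymethoxy)phenyl]lithium | [Li]c1c(F)cc(OCOC)cc1OCOC | intermediate
8 | 3,5-bis(methoxymethoxy)benzyne | COCOC1=CC(OCOC)=CC#C1 | intermediate
9 | [2,4-bis(methoxymethoxy)-6-{2-[4-(triisopropylsilyloxy)phenyl]ethyl}phenyl]magnesium bromide | COCOc1cc(OCOC)c([Mg]Br)c(CCc2ccc(O[Si](C(C)C)(C(C)C)C(C)C)cc2)c1 | intermediate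
10 | methyl 2,4-bis(methoxymethoxy)-6-{2-[4-(triisopropylsilyloxy)phenyl]ethyl}benzoate | COCOc1cc(OCOC)c(C(=O)OC)c(CCc2ccc(O[Si](C(C)C)(C(C)C)C(C)C)cc2)c1 | intermediate
11 | methyl 2,4-dihydroxy-6-{2-[4-(triisopropylsilyloxy)phenyl]ethyl}benzoate | COC(=O)c1c(O)cc(O)cc1CCc1ccc(O[Si](C(C)C)(C(C)C)C(C)C)cc1 | intermediate
12 | methyl 4-(tert-butyldimethylsilyloxy)-2-hydroxy-6-{2-[4-(triisopropylsilyloxy)phenyl]ethyl}benzoate | COC(=O)c1c(O)cc(O[Si](C)(C)C(C)(C)C)cc1CCc1ccc(O[Si](C(C)C)(C(C)C)C(C)C)cc1 | intermediate
13 | 2-methylbut-3-en-2-ol | C=CC(C)(C)O | starting material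
14 | lithium 2-methylbut-3-en-2-olate | [Li]OC(C)(C)C=C | intermediate
15 | tert-butyl 2-methylbut-3-en-2-yl carbonate | C=CC(C)(C)OC(=O)OC(C)(C)C | intermediate
16 | methyl 4-(tert-butyldimethylsilyloxy)-2-[(2-methylbut-3-en-2-yl)oxy]-6-{2-[4-(triisopropylsilyloxy)phenyl]ethyl}benzoate | COC(=O)c1c(OC(C)(C)C=C)cc(O[Si](C)(C)C(C)(C)C)cc1CCc1ccc(O[Si](C(C)C)(C(C)C)C(C)C)cc1 | intermediate
17 | methyl 4-(tert-butyldimethylsilyloxy)-5-(3-methylbut-2-en-1-yl)-6-oxo-2-{2-[4-(triisopropylsilyloxy)phenyl]ethyl}cyclohexa-1,3-diene-1-carboxylate (racemic at C5, transient) | COC(=O)C1=C(CCc2ccc(O[Si](C(C)C)(C(C)C)C(C)C)cc2)C=C(O[Si](C)(C)C(C)(C)C)C(CC=C(C)C)C1=O | intermediate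
18 | methyl 4-(tert-butyldimethylsilyloxy)-2-hydroxy-3-(3-methylbut-2-en-1-yl)-6-{2-[4-(triisopropylsilyloxy)phenyl]ethyl}benzoate | COC(=O)c1c(O)c(CC=C(C)C)c(O[Si](C)(C)C(C)(C)C)cc1CCc1ccc(O[Si](C(C)C)(C(C)C)C(C)C)cc1 | intermediate
19 | methyl 2,4-dihydroxy-6-[2-(4-hydroxyphenyl)ethyl]-3-(3-methylbut-2-en-1-yl)benzoate | COC(=O)c1c(O)c(CC=C(C)C)c(O)cc1CCc1ccc(O)cc1 | intermediate
20 | 3-methylbut-2-enal | CC(C)=CC=O | starting material
21 | methyl 6-hydroxy-2-[2-(4-hydroxyphenyl)ethyl]-5-(3-methylbut-2-en-1-yl)-3-(3-methylbut-2-en-1-ylidene)-4-oxocyclohexa-1,5-diene-1-carboxylate | COC(=O)C1=C(CCc2ccc(O)cc2)C(=CC=C(C)C)C(=O)C(CC=C(C)C)=C1O | intermediate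
22 | methyl 7-hydroxy-5-[2-(4-hydroxyphenyl)ethyl]-2,2-dimethyl-8-(3-methylbut-2-en-1-yl)-2H-chromene-6-carboxylate | COC(=O)c1c(O)c(CC=C(C)C)c2c(c1CCc1ccc(O)cc1)C=CC(C)(C)O2 | target

## Step count and least certain steps

Total: 11 steps. Longest linear sequence: 9 steps (3 → 4 → 5 → 10 → 11 → 12 → 16 → 18 → 19 → 22, steps 2, 3, 4, 5, 6, 8, 9, 10 and 11).

**Step 4 (key step).** Three things may go wrong.
- Deprotonation at the carbon between the two acetals instead of beside fluorine. That anion cannot eliminate and is simply acylated.
- Addition of unreacted 7 to 8 if elimination outruns capture by 5, which gives biaryl coupling.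
- Incomplete acylation of the hindered 9 while 6 is consumed by surplus 5.

Fallback, from 5 and returning at 10: 5-bromobenzene-1,3-diol F1 is converted as in step 1 into 1-bromo-3,5-bis(methoxymethoxy)benzene F2. Kumada coupling of F2 with 5 under PdCl2(dppf) in THF gives {4-[2-(3,5-bis(methoxymethoxy)phenyl)ethyl]phenoxy}triisopropylsilane F3. NBS in MeCN at 0 °C brominates F3 ortho to the chain and para to an acetal oxygen, the usual site for 5-alkylresorcinol diethers, giving {4-[2-(2-bromo-3,5-bis(methoxymethoxy)phenyl)ethyl]phenoxy}triisopropylsilane F4. Bromine–lithium exchange with n-BuLi at −78 °C gives [2,4-bis(methoxymethoxy)-6-{2-[4-(triisopropylsilyloxy)phenyl]ethyl}phenyl]lithium F5, which is acylated by 6 to give 10.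

**Step 8.** The chelated, ester-flanked O2 hydroxyl is a poor nucleophile. Conversion may stall, or reversible ionization may drift the product to the linear prenyl ether or to C-allylation.

Fallback, from 12 and returning at 16: copper-catalysed propargylation of 12 with 3-chloro-3-methylbut-1-yne F6 (CuCl2·2H2O cat., DBU, MeCN, 0 °C) gives methyl 4-(tert-butyldimethylsilyloxy)-2-[(2-methylbut-3-yn-2-yl)oxy]-6-{2-[4-(triisopropylsilyloxy)phenyl]ethyl}benzoate F7. Partial hydrogenation of F7 over Pd/CaCO3 poisoned with Pb(OAc)2 and quinoline gives 16.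

**Step 11.** C5 is crowded between O4 and the C6 chain, so the condensation may be slow. Competing attack by ring C or polymerization of 20 could then take over, and long heating risks closure of the prenyl group onto a phenol.

Fallback, from 18 and returning at 22: catalytic K2CO3 in MeOH at 0 °C removes only the O4 silyl ether, whose phenoxide is stabilized by the para ester, to give methyl 2,4-dihydroxy-3-(3-methylbut-2-en-1-yl)-6-{2-[4-(triisopropylsilyloxy)phenyl]ethyl}benzoate F8. O4-selective propargylation with F6 (CuCl2·2H2O cat., DBU, MeCN) gives methyl 2-hydroxy-3-(3-methylbut-2-en-1-yl)-4-[(2-methylbut-3-yn-2-yl)oxy]-6-{2-[4-(triisopropylsilyloxy)phenyl]ethyl}benzoate F9. Heating in xylene at 140 °C triggers propargyl Claisen shift to C5, tautomerization, 1,5-hydrogen shift and oxa-6π closure to methyl 7-hydroxy-2,2-dimethyl-8-(3-methylbut-2-en-1-yl)-5-{2-[4-(triisopropylsilyloxy)phenyl]ethyl}-2H-chromene-6-carboxylate F10. TBAF/AcOH then gives 22.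

**Step 5.** Cleavage of the O4 acetal, which is deactivated by the para ester, may need conditions under which the ring C silyl ether starts to solvolyse, so the two protecting groups may not be cleanly distinguished.

Fallback, from 10 and returning at 19: the acid treatment is pushed (HCl, MeOH, 60 °C) until all three groups are gone, giving methyl 2,4-dihydroxy-6-[2-(4-hydroxyphenyl)ethyl]benzoate F11. TBSCl (2.2 equiv) and imidazole silylate the two non-chelated phenols to give methyl 4-(tert-butyldimethylsilyloxy)-6-{2-[4-(tert-butyldimethylsilyloxy)phenyl]ethyl}-2-hydroxybenzoate F12. The operations of steps 8 to 10 then follow: etherification with 15 gives methyl 4-(tert-butyldimethylsilyloxy)-6-{2-[4-(tert-butyldimethylsilyloxy)phenyl]ethyl}-2-[(2-methylbut-3-en-2-yl)oxy]benzoate F13, Claisen shift gives methyl 4-(tert-butyldimethylsilyloxy)-6-{2-[4-(tert-butyldimethylsilyloxy)phenyl]ethyl}-2-hydroxy-3-(3-methylbut-2-en-1-yl)benzoate F14, and TBAF/AcOH gives 19.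

## Further compounds

F1 | step 4 | 5-bromobenzene-1,3-diol | Oc1cc(O)cc(Br)c1
F2 | step 4 | 1-bromo-3,5-bis(methoxymethoxy)benzene | COCOc1cc(Br)cc(OCOC)c1
F3 | step 4 | {4-[2-(3,5-bis(methoxymethoxy)phenyl)ethyl]phenoxy}triisopropylsilane | COCOc1cc(OCOC)cc(CCc2ccc(O[Si](C(C)C)(C(C)C)C(C)C)cc2)c1
F4 | step 4 | {4-[2-(2-bromo-3,5-bis(methoxymethoxy)phenyl)ethyl]phenoxy}triisopropylsilane | COCOc1cc(OCOC)c(Br)c(CCc2ccc(O[Si](C(C)C)(C(C)C)C(C)C)cc2)c1
F5 | step 4 | [2,4-bis(methoxymethoxy)-6-{2-[4-(triisopropylsilyloxy)phenyl]ethyl}phenyl]lithium | COCOc1cc(OCOC)c([Li])c(CCc2ccc(O[Si](C(C)C)(C(C)C)C(C)C)cc2)c1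
F6 | step 8 | 3-chloro-3-methylbut-1-yne | CC(C)(Cl)C#C
F7 | step 8 | methyl 4-(tert-butyldimethylsilyloxy)-2-[(2-methylbut-3-yn-2-yl)oxy]-6-{2-[4-(triisopropylsilyloxy)phenyl]ethyl}benzoate | COC(=O)c1c(OC(C)(C)C#C)cc(O[Si](C)(C)C(C)(C)C)cc1CCc1ccc(O[Si](C(C)C)(C(C)C)C(C)C)cc1
F8 | step 11 | methyl 2,4-dihydroxy-3-(3-methylbut-2-en-1-yl)-6-{2-[4-(triisopropylsilyloxy)phenyl]ethyl}benzoate | COC(=O)c1c(O)c(CC=C(C)C)c(O)cc1CCc1ccc(O[Si](C(C)C)(C(C)C)C(C)C)cc1
F9 | step 11 | methyl 2-hydroxy-3-(3-methylbut-2-en-1-yl)-4-[(2-methylbut-3-yn-2-yl)oxy]-6-{2-[4-(triisopropylsilyloxy)phenyl]ethyl}benzoate | COC(=O)c1c(O)c(CC=C(C)C)c(OC(C)(C)C#C)cc1CCc1ccc(O[Si](C(C)C)(C(C)C)C(C)C)cc1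
F10 | step 11 | methyl 7-hydroxy-2,2-dimethyl-8-(3-methylbut-2-en-1-yl)-5-{2-[4-(triisopropylsilyloxy)phenyl]ethyl}-2H-chromene-6-carboxylate | COC(=O)c1c(O)c(CC=C(C)C)c2c(c1CCc1ccc(O[Si](C(C)C)(C(C)C)C(C)C)cc1)C=CC(C)(C)O2
F11 | step 5 | methyl 2,4-dihydroxy-6-[2-(4-hydroxyphenyl)ethyl]benzoate | COC(=O)c1c(O)cc(O)cc1CCc1ccc(O)cc1
F12 | step 5 | methyl 4-(tert-butyldimethylsilyloxy)-6-{2-[4-(tert-butyldimethylsilyloxy)phenyl]ethyl}-2-hydroxybenzoate | COC(=O)c1c(O)cc(O[Si](C)(C)C(C)(C)C)cc1CCc1ccc(O[Si](C)(C)C(C)(C)C)cc1
F13 | step 5 | methyl 4-(tert-butyldimethylsilyloxy)-6-{2-[4-(tert-butyldimethylsilyloxy)phenyl]ethyl}-2-[(2-methylbut-3-en-2-yl)oxy]benzoate | COC(=O)c1c(OC(C)(C)C=C)cc(O[Si](C)(C)C(C)(C)C)cc1CCc1ccc(O[Si](C)(C)C(C)(C)C)cc1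
F14 | step 5 | methyl 4-(tert-butyldimethylsilyloxy)-6-{2-[4-(tert-butyldimethylsilyloxy)phenyl]ethyl}-2-hydroxy-3-(3-methylbut-2-en-1-yl)benzoate | COC(=O)c1c(O)c(CC=C(C)C)c(O[Si](C)(C)C(C)(C)C)cc1CCc1ccc(O[Si](C)(C)C(C)(C)C)cc1
A1 | alternative 1 | methyl 3-(3-methylbut-2-enyl)-2,4-dioxo-6-{2-[4-(triisopropylsilyloxy)phenyl]ethyl}cyclohexane-1-carboxylate (enol and diastereomer mixture) | COC(=O)C1C(=O)C(CC=C(C)C)C(=O)CC1CCc1ccc(O[Si](C(C)C)(C(C)C)C(C)C)cc1
A2 | alternative 1 | (3E)-8-methyl-1-[4-(triisopropylsilyloxy)phenyl]nona-3,7-dien-5-one | CC(C)=CCCC(=O)/C=C/CCc1ccc(O[Si](C(C)C)(C(C)C)C(C)C)cc1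
A3 | alternative 1 | dimethyl malonate | COC(=O)CC(=O)OC
A4 | alternative 2 | methyl 2,4-dihydroxy-3-(3-methylbut-2-enyl)-6-{2-[4-(tert-butyldimethylsilyloxy)phenyl]ethyl}benzoate | COC(=O)c1c(O)c(CC=C(C)C)c(O)cc1CCc1ccc(O[Si](C)(C)C(C)(C)C)cc1
A5 | alternative 2 | 1-methoxy-2-(3-methylbut-2-enyl)-1,3-bis(trimethylsilyloxy)buta-1,3-diene | COC(O[Si](C)(C)C)=C(CC=C(C)C)C(=C)O[Si](C)(C)C
A6 | alternative 2 | methyl 5-[4-(tert-butyldimethylsilyloxy)phenyl]pent-2-ynoate | COC(=O)C#CCCc1ccc(O[Si](C)(C)C(C)(C)C)cc1
A7 | alternative 3 | methyl 7-hydroxy-5-{2-[4-(tert-butyldimethylsilyloxy)phenyl]ethyl}-2,2-dimethyl-8-(3-methylbut-2-enyl)-2H-chromene-6-carboxylate | COC(=O)c1c(O)c(CC=C(C)C)c2OC(C)(C)C=Cc2c1CCc1ccc(O[Si](C)(C)C(C)(C)C)cc1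
A8 | alternative 3 | methyl 5-formyl-2,4-dihydroxy-3-(3-methylbut-2-enyl)-6-{2-[4-(tert-butyldimethylsilyloxy)phenyl]ethyl}benzoate | COC(=O)c1c(O)c(CC=C(C)C)c(O)c(C=O)c1CCc1ccc(O[Si](C)(C)C(C)(C)C)cc1
A9 | alternative 3 | 2-methylprop-1-enylmagnesium bromide | CC(C)=C[Mg]Br
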